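## The problem

Atom labels used throughout: chromene O1, C2, C3=C4, C4a, C5 (OH), C6, C7 (CH3), C8, C8a; chain C1' (on C2) and C2'; cyclohexane C1'' (bears the chain), C2'' (bears CO2H), C3''–C5'', C6'' (CMe2). In the systematic names C2'' is ring C1 and C1'' is ring C2.

The target joins a 2,2-disubstituted 2H-chromene to a trisubstituted cyclohexane through a two-carbon chain. It has three stereocentres: the quaternary ether carbon C2 (R) and the vicinal pair C1'' (R) and C2'' (S), which are trans on the ring. C2 and C1'' are separated by two methylene groups, so neither can steer the other and each needs its own source of chirality. C2'' is α to a carboxyl group and next to C1'', so it can be corrected by enolisation under the control of C1''. C2 is a tertiary carbon that is both allylic and an aryl ether; ionisation of C2–O1 or reversible oxa-6π ring opening of the pyran (heat, light, acid) would erode it. The electron-rich C3=C4 bond and the free phenol also rule out strong acid and oxidants late in the route, so the chromene should be closed last and the C2–O bond taken intact from a precursor. The enabling feature is twofold. C1'' lies between a carbon that can temporarily be a malonate (C2'') and a quaternary carbon without stereochemistry (C6''). C2, with its methyl group, oxygen, vinyl group (inner carbon = C3) and the C1'–C2' chain, is the carbinol end of (R)-linalool, whose C6 becomes C1'' once the trisubstituted alkene is cleaved. The cyclohexane then needs only the C1''–C6'' and C2''–C3'' bonds, and one four-carbon reagent can deliver both.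

## Retrosynthesis

**26 ⇒ 24.** Only the C5 phenol is unmasked last. A MOM ether is chosen because it directs the ortho-lithiation that builds the arene and survives alkoxide, ylide and ruthenium carbene. The forward step must cleave an aryl acetal without protonating the chromene, which calls for a buffered silyl triflate rather than a protic acid.

**24 ⇒ 23 (cut C3=C4).** Ring-closing metathesis is preferred over closures that make or break the C2–O1 bond. Those pass through a tertiary allylic cation or an achiral dienone and would give racemic C2. Diene 23 is acyclic at the pyran and already holds every carbon except the ethene that is lost. The forward step needs a ruthenium carbene that tolerates a free acid and reacts at two hindered terminal alkenes at 40 °C.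

**23 ⇒ 22 ⇒ 17 + 21 (cut C4=CH2, then O1–C8a).** The styrene comes from aldehyde 22 by Wittig methylenation. The same formyl group activates fluoride displacement in 21, so the aryl ether is made by nucleophilic aromatic substitution with the tertiary alkoxide of 17. The carbinol C–O bond is never broken, so C2 keeps the linalool configuration. This splits the molecule into a small arene and the complete terpenoid half. The forward step asks a hindered alkoxide to attack a singly activated fluoroarene; the carboxylate of 17 is a spectator that cannot be epimerised.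

**21 ⇒ 19 ⇒ 18.** The formyl carbon is introduced between fluorine and the MOM ether of 19 by directed ortho-metalation. Ether 19 is the MOM derivative of commercial 3-fluoro-5-methylphenol 18. The substitution pattern (CH3 para to the formyl group) follows from the cooperative directing effect.

**17 ⇒ 15 ⇒ 14 ⇒ 13.** Desilylation and saponification lead back to trans ester 15, equilibration to epimer mixture 14, and dealkoxycarbonylation to gem-diester 13. All hot or strongly basic operations are placed here, before the aryl tert-allyl ether (prone to Claisen rearrangement) and the chromene exist. C2'' is created by decarboxylation and then set by thermodynamics under the control of C1''.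

**13 ⇒ 6 + 11 (cut C1''–C6'' and C2''–C3'').** This is the key disconnection. Cutting at the quaternary carbon turns C6'' into a tertiary radical and C1'' into the β-carbon of alkylidene malonate 6; cutting C2''–C3'' turns the ring closure into a malonate alkylation. Other ring cuts (C1''–C2'', or C5''–C6'' as in Alternative 2) need longer precursors or leave an extra carbonyl to remove. The precursors are an acyclic linalool derivative and a four-carbon acid derivative. The free acid 10 is not used directly: under the base needed for oxidative decarboxylation its carboxylate would lactonise onto its own chloride (6-exo-tet, helped by the α-gem-dimethyl group) and would bind the Lewis acid. Its N-(acyloxy)phthalimide 11 avoids both. The forward step must discriminate the malonate alkene from the vinyl group, select one face of C1'' without help from C2, and close a congested ring.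

**6 ⇒ 4 + 5; 4 ⇒ 2 ⇒ 1.** Knoevenagel condensation of aldehyde 4 with dimethyl malonate 5 gives 6. Aldehyde 4 comes from selective ozonolysis of silyl ether 2, made from (R)-linalool 1. The silyl ether is needed because the free 4-hydroxy aldehyde would close to a lactol and the free alcohol would add to the alkylidene malonate.

**11 ⇒ 10 ⇒ 7 + 8.** Ester 11 is made from acid 10 by carbodiimide coupling. Acid 10 comes from the dianion of isobutyric acid 7 and 1-bromo-3-chloropropane 8, with bromide leaving in preference to chloride.

## Roads not taken

Alternative 1: The cut is again C3=C4, but made early and in a group-selective sense. The achiral triene 2-ethenyl-1-(methoxymethoxy)-5-methyl-3-[(3-methylpenta-1,4-dien-3-yl)oxy]benzene A1 would be closed by the chiral molybdenum alkylidene Mo(N-2,6-iPr2C6H3)(CHCMe2Ph)(3,3'-di-tert-butyl-5,5',6,6'-tetramethylbiphenyl-2,2'-diolate). The styrene would react with one of the two enantiotopic vinyl groups to give (2R)-2-ethenyl-5-(methoxymethoxy)-2,7-dimethyl-2H-chromene A2.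
- Merits: C2 is set by catalysis from achiral material, and the pyran ring and its stereocentre arise in one step.
- Weak points: the catalyst is air- and moisture-sensitive and untested on a styrene flanked by two ortho oxygens. A1 is a doubly allylic tertiary aryl ether that is no easier to make than 22 and more prone to ionise. The remaining vinyl group of A2 supplies only C1' and C2', so the cyclohexane with its two stereocentres still has to be built or attached. Hydroformylation of A2 would lead to the same annulation as here, but the light-, heat- and acid-sensitive chromene would then be carried through photochemistry, a 150 °C dealkoxycarbonylation and hot base.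
- Comparison: this road is better in that it needs no chiral-pool material and no tertiary-alkoxide arylation of a late intermediate. The chosen plan sets against it a C2 centre bought from linalool and a chromene that is made only after all harsh steps.

Alternative 2: Here the ring stereocentre comes from the chiral pool. (R)-Limonene A3 would be opened at its ring alkene and elaborated to the vinyl ketone methyl 2-[(3R)-2-methyl-5-(2-methyl-1,3-dioxolan-2-yl)pent-1-en-3-yl]-3-oxopent-4-enoate A4. Hydrogen-atom transfer from an iron hydride (Fe(acac)3, PhSiH3, ethanol) to the isopropenyl group would give the tertiary C6'' radical. It would add to the terminal enone carbon (6-endo-trig, forming C5''–C6'') to give methyl (2R)-3,3-dimethyl-2-[2-(2-methyl-1,3-dioxolan-2-yl)ethyl]-6-oxocyclohexane-1-carboxylate A5.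
- Merits: C1'' is secure from A3, and radical cyclisations of this kind onto enones are well established for quaternary carbons.
- Weak points: A5 carries a ketone at C3'' that must be removed. Several steps are spent differentiating the two carbonyl groups obtained from A3. Above all, C2 must later be created from a methyl ketone by vinyl addition with no control from the remote ring centres.
- Comparison: this road is better for C1'', which the chosen plan entrusts to an untested catalyst-controlled radical addition. It is worse for C2, a quaternary carbinol that is much harder to set by reagent control than a tertiary carbon made by conjugate addition. The chosen plan buys the harder centre and creates the easier one, and it needs no deoxygenation.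

Alternative 3: This is a different closure of the pyran, by O1–C8a. The bromoaryl (Z)-alkenyl carbinol methyl (1S,2R)-2-[(3R,4Z)-5-[2-bromo-6-(methoxymethoxy)-4-methylphenyl]-3-hydroxy-3-methylpent-4-en-1-yl]-3,3-dimethylcyclohexane-1-carboxylate A6 would be cyclised with zerovalent palladium (from Pd(OAc)2 and 2-(di-tert-butylphosphino)-1,1'-binaphthyl, Cs2CO3). The product would be methyl (1S,2R)-2-{2-[(2R)-5-(methoxymethoxy)-2,7-dimethyl-2H-chromen-2-yl]ethyl}-3,3-dimethylcyclohexane-1-carboxylate A7.
- Merits: the intramolecular palladium etherification of a tertiary alcohol is probably more dependable than an intermolecular substitution at a weakly activated fluoroarene, and it keeps the C2–O bond intact.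
- Weak points: A6 needs a Z-styrenyl bromide. That means an alkynyl rather than a vinyl carbinol, a Sonogashira coupling on a differentiated dihaloarene and a semi-hydrogenation (Pd/CaCO3 poisoned with Pb(OAc)2 and quinoline) beside an aryl bromide. These are several more steps than the three used here, with Z/E isomerisation and Heck-type pathways as risks. It also ends at an ester that must be saponified hot with the chromene in place. The cyclohexane is not addressed at all, so this is only another endgame.
- Comparison: this road is better for the C–O bond itself. The chosen plan sets against it that linalool's vinyl group is used as it stands and that the acid is freed before the chromene is formed.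

Key step: step 6

Remarks on the chemistry:
- Commercial (R)-(−)-linalool is taken as enantiomerically pure; its enantiomeric purity is to be checked before use.
- tBu-box is 2,2'-(propane-2,2-diyl)bis(4-tert-butyl-4,5-dihydro-1,3-oxazole). The sense of induction in step 6 cannot be derived from precedent, so the ligand enantiomer that favours the required face is chosen by trial; both are equally available.

## Route

Step 1
Reactants: 1 (R)-linalool, (3R)-3,7-dimethylocta-1,6-dien-3-ol
Product: 2 triethyl{[(3R)-3,7-dimethylocta-1,6-dien-3-yl]oxy}silane
Conditions: Et3SiOTf, 2,6-lutidine, CH2Cl2, 0 °C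
Reagents that add atoms: triethylsilyl trifluoromethanesulfonate, CC[Si](CC)(CC)OS(=O)(=O)C(F)(F)F
Why: O-Silylation with a silyl triflate and 2,6-lutidine works on hindered tertiary alcohols and touches no bond at C3, so the configuration is kept; the ether is needed because the free 4-hydroxy aldehyde would close to a lactol and the free alcohol would add (oxa-Michael) to the alkylidene malonate.

Step 2
Reactants: 2 triethyl{[(3R)-3,7-dimethylocta-1,6-dien-3-yl]oxy}silane
Product: 4 (4R)-4-methyl-4-(triethylsilyloxy)hex-5-enal, via ozonide 3 (not isolated)
Conditions: O3, Sudan Red 7B (indicator), CH2Cl2, −78 °C; then PPh3, −78 °C → rt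
Reagents that add atoms: ozone, [O-][O+]=O
Why: Ozonolysis is electrophilic, so the trisubstituted alkene should react far faster than the monosubstituted vinyl group, and the dye marks the end point; PPh3 reduces ozonide 3 to aldehyde 4 and acetone.

Step 3
Reactants: 4 (4R)-4-methyl-4-(triethylsilyloxy)hex-5-enal; 5 dimethyl malonate
Product: 6 dimethyl 2-[(4R)-4-methyl-4-(triethylsilyloxy)hex-5-en-1-ylidene]propanedioate
Conditions: piperidine (0.1 equiv), AcOH (0.1 equiv), 4 Å MS, CH2Cl2, rt
Reagents that add atoms: none
Why: Knoevenagel condensation under buffered piperidinium acetate catalysis; the mild conditions should leave the tertiary allylic silyl ether and the stereocentre untouched.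

Step 4
Reactants: 7 isobutyric acid; 8 1-bromo-3-chloropropane
Product: 10 5-chloro-2,2-dimethylpentanoic acid, via dilithium enediolate 9 (not isolated)
Conditions: LiN(iPr)2 (2.1 equiv), THF, 0 °C → rt; then 8, −78 °C → 0 °C; cold 1 M HCl
Reagents that add atoms: none
Why: α-Alkylation of the carboxylic acid dianion: the enediolate carbon should displace bromide much faster than chloride, which is kept for the ring closure; the cold acidic quench returns the acid before the carboxylate can lactonise.

Step 5
Reactants: 10 5-chloro-2,2-dimethylpentanoic acid
Product: 11 1,3-dioxoisoindolin-2-yl 5-chloro-2,2-dimethylpentanoate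
Conditions: N-hydroxyphthalimide, iPrN=C=NiPr, DMAP (cat.), CH2Cl2, rt
Reagents that add atoms: N-hydroxyphthalimide, ON1C(=O)c2ccccc2C1=O
Why: Carbodiimide (Steglich-type) esterification to the redox-active N-(acyloxy)phthalimide; masking the carboxyl group removes the carboxylate that would lactonise onto the chloride or bind the Lewis acid of step 6.

Step 6
Reactants: 6 dimethyl 2-[(4R)-4-methyl-4-(triethylsilyloxy)hex-5-en-1-ylidene]propanedioate; 11 1,3-dioxoisoindolin-2-yl 5-chloro-2,2-dimethylpentanoate
Product: 13 dimethyl (2S)-3,3-dimethyl-2-[(3R)-3-methyl-3-(triethylsilyloxy)pent-4-en-1-yl]cyclohexane-1,1-dicarboxylate, via open-chain chloro malonate 12 (not isolated)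
Conditions: [Ir(dF(CF3)ppy)2(dtbbpy)]PF6 (1 mol %), Hantzsch ester (1.5 equiv), Mg(NTf2)2 (1.0 equiv), tBu-box (1.1 equiv; ligand enantiomer chosen to give 13), 4 Å MS, CH2Cl2, blue LEDs, −20 °C; then solvent exchange to DMF, Cs2CO3 (3 equiv), NaI (0.2 equiv), 50 °C
Reagents that add atoms: none
Why: Proposed new method: the excited trivalent iridium complex is reduced by the Hantzsch ester, the divalent iridium passes an electron to 11, which loses phthalimide anion and CO2, and the nucleophilic tertiary radical adds to C1'' of magnesium-chelated 6 (C1''–C6''), after which the malonyl radical is reduced and protonated by the oxidised dihydropyridine to give 12. In the second stage Cs2CO3 deprotonates the malonate and the carbanion displaces the primary chloride (iodide after exchange) in a 6-exo-tet SN2 closure that forms C2''–C3'' and the cyclohexane, helped by the gem-dimethyl group in the tether. The closest known reaction types are photoreductive decarboxylative Giese additions of tertiary N-(acyloxy)phthalimides to alkylidene malonates, radical addition–polar cyclisation sequences in which the reduced adduct displaces a halide, and chiral Lewis acid-controlled radical conjugate additions to chelating acceptors; not yet shown are the halide carried by the radical partner and catalyst-set configuration at the β-carbon of an alkylidene malonate. The new stereocentre C1'' (S by the sequence rule in the gem-diester, the same arrangement as R in the target) must be set by the magnesium bis(oxazoline) chelate of the two ester carbonyls, which has to leave the Re face of C1'' open, because C2 lies two methylene groups away and exerts no control. Chemoselectivity for the alkylidene malonate over the isolated vinyl group follows from the polarity match of the nucleophilic radical with the electron-poor alkene. Face selectivity requires complexed 6 to outrun free 6, hence a full equivalent of Lewis acid and low temperature.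

Step 7
Reactants: 13 dimethyl (2S)-3,3-dimethyl-2-[(3R)-3-methyl-3-(triethylsilyloxy)pent-4-en-1-yl]cyclohexane-1,1-dicarboxylate
Product: 14 methyl (2R)-3,3-dimethyl-2-[(3R)-3-methyl-3-(triethylsilyloxy)pent-4-en-1-yl]cyclohexane-1-carboxylate (both C1 epimers)
Conditions: LiCl, H2O, DMSO, 150 °C
Reagents that add atoms: none
Why: Krapcho dealkoxycarbonylation: chloride demethylates one ester by SN2 at the O-methyl carbon, which is indifferent to the congestion around C2'', and the carboxylate loses CO2; protonation of the ester enolate is kinetic, so both C2'' epimers are expected while C1'' is untouched (its descriptor changes to R only because the priorities change).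

Step 8
Reactants: 14 methyl (2R)-3,3-dimethyl-2-[(3R)-3-methyl-3-(triethylsilyloxy)pent-4-en-1-yl]cyclohexane-1-carboxylate (both C1 epimers)
Product: 15 methyl (1S,2R)-3,3-dimethyl-2-[(3R)-3-methyl-3-(triethylsilyloxy)pent-4-en-1-yl]cyclohexane-1-carboxylate
Conditions: NaOMe (0.3 equiv), MeOH, 65 °C; chromatography, cis ester resubmitted
Reagents that add atoms: none
Why: Base-mediated epimerisation through the ester enolate (thermodynamic control by C1''): the trans isomer can place ester and chain both equatorial, whereas the cis isomer must put the chain axial or the ester syn-diaxial to a C6'' methyl group; the bias is estimated at about one gauche interaction, so the minor cis ester is separated and recycled.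

Step 9
Reactants: 15 methyl (1S,2R)-3,3-dimethyl-2-[(3R)-3-methyl-3-(triethylsilyloxy)pent-4-en-1-yl]cyclohexane-1-carboxylate
Product: 17 (1S,2R)-2-[(3R)-3-hydroxy-3-methylpent-4-en-1-yl]-3,3-dimethylcyclohexane-1-carboxylic acid, via hydroxy ester 16 (not isolated)
Conditions: Bu4NF, THF, rt; then LiOH·H2O, MeOH/H2O, 60 °C; 1 M HCl to pH 3, 0 °C
Reagents that add atoms: lithium hydroxide, [Li+].[OH-]
Why: Fluoride cleaves the silyl ether and hydroxide then saponifies the equatorial methyl ester (acyl substitution), which should be much faster than α-deprotonation; once formed, the carboxylate cannot epimerise in the later basic steps.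

Step 10
Reactants: 18 3-fluoro-5-methylphenol
Product: 19 1-fluoro-3-(methoxymethoxy)-5-methylbenzene
Conditions: MOMCl, iPr2NEt, CH2Cl2, 0 °C → rt
Reagents that add atoms: chloromethyl methyl ether, COCCl
Why: O-Alkylation of the phenol to the MOM ether, chosen because it directs the next lithiation and resists alkoxide, ylide and ruthenium carbene.

Step 11
Reactants: 19 1-fluoro-3-(methoxymethoxy)-5-methylbenzene
Product: 21 2-fluoro-6-(methoxymethoxy)-4-methylbenzaldehyde, via aryllithium 20 (not isolated)
Conditions: n-BuLi, THF, −78 °C; then DMF, −78 °C → 0 °C; aq. NH4Cl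
Reagents that add atoms: N,N-dimethylformamide, CN(C)C=O
Why: Directed ortho-metalation: the proton between fluorine and the MOM ether is activated by both groups, so lithiation is expected only there; aryllithium 20 is kept at −78 °C to prevent loss of LiF (aryne formation) and is formylated by DMF.

Step 12
Reactants: 17 (1S,2R)-2-[(3R)-3-hydroxy-3-methylpent-4-en-1-yl]-3,3-dimethylcyclohexane-1-carboxylic acid; 21 2-fluoro-6-(methoxymethoxy)-4-methylbenzaldehyde
Product: 22 (1S,2R)-2-[(3R)-3-[2-formyl-3-(methoxymethoxy)-5-methylphenoxy]-3-methylpent-4-en-1-yl]-3,3-dimethylcyclohexane-1-carboxylic acid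
Conditions: KN(SiMe3)2 (2.05 equiv), THF/DMF, 0 °C; then 21, 0 °C → rt; cold dilute HCl to pH 4
Reagents that add atoms: none
Why: Nucleophilic aromatic substitution (addition–elimination): the tertiary potassium alkoxide attacks the fluorine-bearing carbon ortho to the formyl group, which stabilises the anionic intermediate; the carbinol C–O bond is not broken, so the R configuration from linalool is kept, and the carboxylate is a poor nucleophile that cannot be epimerised.

Step 13
Reactants: 22 (1S,2R)-2-[(3R)-3-[2-formyl-3-(methoxymethoxy)-5-methylphenoxy]-3-methylpent-4-en-1-yl]-3,3-dimethylcyclohexane-1-carboxylic acid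
Product: 23 (1S,2R)-2-[(3R)-3-[2-ethenyl-3-(methoxymethoxy)-5-methylphenoxy]-3-methylpent-4-en-1-yl]-3,3-dimethylcyclohexane-1-carboxylic acid
Conditions: Ph3PCH3Br, KOtBu (3 equiv each), THF, 0 °C → rt; cold dilute HCl to pH 4
Reagents that add atoms: methyltriphenylphosphonium bromide, C[P+](c1ccccc1)(c1ccccc1)c1ccccc1.[Br-]
Why: Wittig methylenation of the non-enolisable aryl aldehyde; the carboxylic acid consumes one equivalent of ylide, hence the excess.

Step 14
Reactants: 23 (1S,2R)-2-[(3R)-3-[2-ethenyl-3-(methoxymethoxy)-5-methylphenoxy]-3-methylpent-4-en-1-yl]-3,3-dimethylcyclohexane-1-carboxylic acid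
Product: 24 (1S,2R)-2-{2-[(2R)-5-(methoxymethoxy)-2,7-dimethyl-2H-chromen-2-yl]ethyl}-3,3-dimethylcyclohexane-1-carboxylic acid
Conditions: second-generation Grubbs catalyst RuCl2(=CHPh)(PCy3)(H2IMes) (5 mol %), CH2Cl2 (0.005 M), 40 °C, dark
Reagents that add atoms: none
Why: Ring-closing metathesis of the styrene with the vinyl group on the quaternary carbinol carbon closes the six-membered pyran ring (C3=C4) with loss of ethene; the ruthenium carbene tolerates the free acid, and mild temperature and exclusion of light guard against electrocyclic ring opening, so C2 stays R.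

Step 15
Reactants: 24 (1S,2R)-2-{2-[(2R)-5-(methoxymethoxy)-2,7-dimethyl-2H-chromen-2-yl]ethyl}-3,3-dimethylcyclohexane-1-carboxylic acid
Product: 26 (1S,2R)-2-{2-[(2R)-5-hydroxy-2,7-dimethyl-2H-chromen-2-yl]ethyl}-3,3-dimethylcyclohexane-1-carboxylic acid, via bis(trimethylsilyl) derivative 25 (not isolated)
Conditions: Me3SiOTf, 2,2'-bipyridyl, MeCN, 0 °C → rt; then H2O, rt; dark
Reagents that add atoms: none
Why: Silyl triflate buffered by 2,2'-bipyridyl converts aromatic MOM ethers into aryl silyl ethers without free protic acid (the carboxylic acid is silylated in passing), and water then hydrolyses both silyl groups of 25; the near-neutral conditions are chosen to avoid protonation of the chromene alkene and ionisation of the C2–O1 bond.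

## Compound list

1 | (R)-linalool, (3R)-3,7-dimethylocta-1,6-dien-3-ol | C=C[C@](C)(O)CCC=C(C)C | starting material
2 | triethyl{[(3R)-3,7-dimethylocta-1,6-dien-3-yl]oxy}silane | C=C[C@](C)(O[Si](CC)(CC)CC)CCC=C(C)C | intermediate
3 | 3,3-dimethyl-5-[(3R)-3-methyl-3-(triethylsilyloxy)pent-4-en-1-yl]-1,2,4-trioxolane (ozonide, not isolated) | C=C[C@](C)(O[Si](CC)(CC)CC)CCC1OOC(C)(C)O1 | intermediate
4 | (4R)-4-methyl-4-(triethylsilyloxy)hex-5-enal | C=C[C@](C)(O[Si](CC)(CC)CC)CCC=O | intermediate
5 | dimethyl malonate | COC(=O)CC(=O)OC | starting material
6 | dimethyl 2-[(4R)-4-methyl-4-(triethylsilyloxy)hex-5-en-1-ylidene]propanedioate | C=C[C@](C)(O[Si](CC)(CC)CC)CCC=C(C(=O)OC)C(=O)OC | intermediate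
7 | isobutyric acid | CC(C)C(=O)O | starting material
8 | 1-bromo-3-chloropropane | ClCCCBr | starting material
9 | dilithium enediolate of isobutyric acid (not isolated) | CC(C)=C([O-])[O-].[Li+].[Li+] | intermediate
10 | 5-chloro-2,2-dimethylpentanoic acid | OC(=O)C(C)(C)CCCCl | intermediate
11 | 1,3-dioxoisoindolin-2-yl 5-chloro-2,2-dimethylpentanoate | O=C(ON1C(=O)c2ccccc2C1=O)C(C)(C)CCCCl | intermediate
12 | dimethyl 2-[(3R,6R)-10-chloro-3,7,7-trimethyl-3-(triethylsilyloxy)dec-1-en-6-yl]propanedioate (not isolated) | C=C[C@](C)(O[Si](CC)(CC)CC)CC[C@H](C(C(=O)OC)C(=O)OC)C(C)(C)CCCCl | intermediate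
13 | dimethyl (2S)-3,3-dimethyl-2-[(3R)-3-methyl-3-(triethylsilyloxy)pent-4-en-1-yl]cyclohexane-1,1-dicarboxylate | C=C[C@](C)(O[Si](CC)(CC)CC)CC[C@@H]1C(C(=O)OC)(C(=O)OC)CCCC1(C)C | intermediate
14 | methyl (2R)-3,3-dimethyl-2-[(3R)-3-methyl-3-(triethylsilyloxy)pent-4-en-1-yl]cyclohexane-1-carboxylate (both C1 epimers) | C=C[C@](C)(O[Si](CC)(CC)CC)CC[C@@H]1C(C(=O)OC)CCCC1(C)C | intermediate
15 | methyl (1S,2R)-3,3-dimethyl-2-[(3R)-3-methyl-3-(triethylsilyloxy)pent-4-en-1-yl]cyclohexane-1-carboxylate | C=C[C@](C)(O[Si](CC)(CC)CC)CC[C@@H]1[C@@H](C(=O)OC)CCCC1(C)C | intermediate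
16 | methyl (1S,2R)-2-[(3R)-3-hydroxy-3-methylpent-4-en-1-yl]-3,3-dimethylcyclohexane-1-carboxylate (not isolated) | C=C[C@](C)(O)CC[C@@H]1[C@@H](C(=O)OC)CCCC1(C)C | intermediate
17 | (1S,2R)-2-[(3R)-3-hydroxy-3-methylpent-4-en-1-yl]-3,3-dimethylcyclohexane-1-carboxylic acid | C=C[C@](C)(O)CC[C@@H]1[C@@H](C(=O)O)CCCC1(C)C | intermediate
18 | 3-fluoro-5-methylphenol | Cc1cc(O)cc(F)c1 | starting material
19 | 1-fluoro-3-(methoxymethoxy)-5-methylbenzene | Cc1cc(F)cc(OCOC)c1 | intermediate
20 | [2-fluoro-6-(methoxymethoxy)-4-methylphenyl]lithium (not isolated) | [Li]c1c(F)cc(C)cc1OCOC | intermediate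
21 | 2-fluoro-6-(methoxymethoxy)-4-methylbenzaldehyde | O=Cc1c(F)cc(C)cc1OCOC | intermediate
22 | (1S,2R)-2-[(3R)-3-[2-formyl-3-(methoxymethoxy)-5-methylphenoxy]-3-methylpent-4-en-1-yl]-3,3-dimethylcyclohexane-1-carboxylic acid | C=C[C@](C)(Oc1cc(C)cc(OCOC)c1C=O)CC[C@@H]1[C@@H](C(=O)O)CCCC1(C)C | intermediate
23 | (1S,2R)-2-[(3R)-3-[2-ethenyl-3-(methoxymethoxy)-5-methylphenoxy]-3-methylpent-4-en-1-yl]-3,3-dimethylcyclohexane-1-carboxylic acid | C=C[C@](C)(Oc1cc(C)cc(OCOC)c1C=C)CC[C@@H]1[C@@H](C(=O)O)CCCC1(C)C | intermediate
24 | (1S,2R)-2-{2-[(2R)-5-(methoxymethoxy)-2,7-dimethyl-2H-chromen-2-yl]ethyl}-3,3-dimethylcyclohexane-1-carboxylic acid | Cc1cc(OCOC)c2c(c1)O[C@](C)(CC[C@@H]1[C@@H](C(=O)O)CCCC1(C)C)C=C2 | intermediate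
25 | trimethylsilyl (1S,2R)-2-{2-[(2R)-2,7-dimethyl-5-(trimethylsilyloxy)-2H-chromen-2-yl]ethyl}-3,3-dimethylcyclohexane-1-carboxylate (not isolated) | Cc1cc(O[Si](C)(C)C)c2c(c1)O[C@](C)(CC[C@@H]1[C@@H](C(=O)O[Si](C)(C)C)CCCC1(C)C)C=C2 | intermediate
26 | (1S,2R)-2-{2-[(2R)-5-hydroxy-2,7-dimethyl-2H-chromen-2-yl]ethyl}-3,3-dimethylcyclohexane-1-carboxylic acid | Cc1cc(O)c2c(c1)O[C@](C)(CC[C@@H]1[C@@H](C(=O)O)CCCC1(C)C)C=C2 | target

## Step count and least certain steps

Total: 15 steps. Longest linear sequence: 11 steps (steps 1, 2, 3, 6, 7, 8, 9, 12, 13, 14, 15, from (R)-linalool). Steps 4–5 and 10–11 are two-step side branches.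

**Step 6 (key step, proposed new method).**
- What may go wrong: facial discrimination at C1'' may be poor, because the β-carbon lies far from the metal and carries only a primary alkyl chain. Unselective addition to uncomplexed 6 may compete. The Hantzsch ester may transfer hydride to the Lewis acid-activated alkene. The ring closure may be slow because the ring must hold a 1,3-diaxial ester/methyl pair, which would give time for N-alkylation of the phthalimide anion by the chloride.
- Fallback (known chemistry, from aldehyde 4 back to ester 14): Horner–Wadsworth–Emmons olefination of 4 with diethyl {2-[(4S)-4-(diphenylmethyl)-2-oxo-1,3-oxazolidin-3-yl]-2-oxoethyl}phosphonate (LiCl, iPr2NEt, MeCN) should give the enoyl imide (4S)-4-(diphenylmethyl)-3-[(2E,6R)-6-methyl-6-(triethylsilyloxy)octa-2,7-dienoyl]-1,3-oxazolidin-2-one F1. The tertiary radical from 11, generated photoreductively as above but without the bis(oxazoline), is added to the Yb(OTf)3-chelated s-cis imide. The diphenylmethyl group covers the Si face of the β-carbon (auxiliary-controlled radical conjugate addition), so the adduct (4S)-3-[(3R,6R)-3-(5-chloro-2-methylpentan-2-yl)-6-methyl-6-(triethylsilyloxy)oct-7-enoyl]-4-(diphenylmethyl)-1,3-oxazolidin-2-one F2 is expected. Methanolysis (NaOMe, MeOH, 0 °C) releases the auxiliary and gives the open-chain chloro ester methyl (3R,6R)-3-(5-chloro-2-methylpentan-2-yl)-6-methyl-6-(triethylsilyloxy)oct-7-enoate F3. Intramolecular alkylation of its lithium enolate (LiN(iPr)2, THF/DMPU, −78 °C → 0 °C, 6-exo-tet) closes the ring and returns to ester 14, which enters step 8. The cost is that the two bonds are made in separate steps.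

**Step 12 (O-arylation).**
- What may go wrong: conversion may be low, because a hindered tertiary alkoxide meets a fluoroarene activated by one formyl group only. The alkoxide may add reversibly to the aldehyde, and hydride transfer from that adduct may consume the electrophile.
- Fallback (from 21 and 17 back to 22): aldehyde 21 is converted by I2 and aqueous NH3 in THF into 2-fluoro-6-(methoxymethoxy)-4-methylbenzonitrile F4. Its linear nitrile activates comparably but cannot be attacked reversibly or reduce itself, so more forcing conditions are allowed. Substitution with the dipotassium salt of 17 should give (1S,2R)-2-[(3R)-3-[2-cyano-3-(methoxymethoxy)-5-methylphenoxy]-3-methylpent-4-en-1-yl]-3,3-dimethylcyclohexane-1-carboxylic acid F5. Reduction with iBu2AlH (3 equiv, −78 °C) and mild hydrolysis of the aldimine leads back to 22; the aluminium carboxylate is not reduced at this temperature.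

**Step 8 (equilibration).**
- What may go wrong: the thermodynamic bias towards the trans ester may be small, since the cis isomer can escape through a chain-axial chair. Repeated recycling would then be needed.
- Fallback (from 12 back to 15): step 6 is stopped after the photochemical stage and 12 is isolated. Krapcho dealkoxycarbonylation (LiCl, wet DMSO, 150 °C) gives the open-chain chloro ester methyl (3R,6R)-3-(5-chloro-2-methylpentan-2-yl)-6-methyl-6-(triethylsilyloxy)oct-7-enoate F3, the compound also met in the fallback to step 6. Ring closure of its lithium enolate then sets C2'' kinetically. With the C1''–H bond in the enolate plane (least 1,3-allylic strain) and the tether bound to approach from the C6'' side, ester and chain should end up trans, giving 15 directly.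

**Step 15 (MOM removal).**
- What may go wrong: Lewis acid activation may ionise the C2–O1 bond, with loss of configuration at C2, or attack the electron-rich C3=C4 bond.
- Fallback (from 22 back to 26): the MOM group is removed at the aldehyde stage under the same buffered conditions or with dilute HCl in THF. No chromene exists there, and the ether oxygen is deactivated by the ortho formyl group. This gives (1S,2R)-2-[(3R)-3-(2-formyl-3-hydroxy-5-methylphenoxy)-3-methylpent-4-en-1-yl]-3,3-dimethylcyclohexane-1-carboxylic acid F6. Wittig methylenation with excess ylide gives (1S,2R)-2-[(3R)-3-(2-ethenyl-3-hydroxy-5-methylphenoxy)-3-methylpent-4-en-1-yl]-3,3-dimethylcyclohexane-1-carboxylic acid F7. Ring-closing metathesis as in step 14 then delivers 26 in a neutral last step.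

## Further compounds

F1 | step 6 | (4S)-4-(diphenylmethyl)-3-[(2E,6R)-6-methyl-6-(triethylsilyloxy)octa-2,7-dienoyl]-1,3-oxazolidin-2-one | C=C[C@](C)(O[Si](CC)(CC)CC)CC/C=C/C(=O)N1C(=O)OC[C@@H]1C(c1ccccc1)c1ccccc1
F2 | step 6 | (4S)-3-[(3R,6R)-3-(5-chloro-2-methylpentan-2-yl)-6-methyl-6-(triethylsilyloxy)oct-7-enoyl]-4-(diphenylmethyl)-1,3-oxazolidin-2-one | C=C[C@](C)(O[Si](CC)(CC)CC)CC[C@H](CC(=O)N1C(=O)OC[C@@H]1C(c1ccccc1)c1ccccc1)C(C)(C)CCCCl
F3 | step 6 | methyl (3R,6R)-3-(5-chloro-2-methylpentan-2-yl)-6-methyl-6-(triethylsilyloxy)oct-7-enoate | C=C[C@](C)(O[Si](CC)(CC)CC)CC[C@H](CC(=O)OC)C(C)(C)CCCCl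
F4 | step 12 | 2-fluoro-6-(methoxymethoxy)-4-methylbenzonitrile | N#Cc1c(F)cc(C)cc1OCOC
F5 | step 12 | (1S,2R)-2-[(3R)-3-[2-cyano-3-(methoxymethoxy)-5-methylphenoxy]-3-methylpent-4-en-1-yl]-3,3-dimethylcyclohexane-1-carboxylic acid | C=C[C@](C)(Oc1cc(C)cc(OCOC)c1C#N)CC[C@@H]1[C@@H](C(=O)O)CCCC1(C)C
F6 | step 15 | (1S,2R)-2-[(3R)-3-(2-formyl-3-hydroxy-5-methylphenoxy)-3-methylpent-4-en-1-yl]-3,3-dimethylcyclohexane-1-carboxylic acid | C=C[C@](C)(Oc1cc(C)cc(O)c1C=O)CC[C@@H]1[C@@H](C(=O)O)CCCC1(C)C
F7 | step 15 | (1S,2R)-2-[(3R)-3-(2-ethenyl-3-hydroxy-5-methylphenoxy)-3-methylpent-4-en-1-yl]-3,3-dimethylcyclohexane-1-carboxylic acid | C=C[C@](C)(Oc1cc(C)cc(O)c1C=C)CC[C@@H]1[C@@H](C(=O)O)CCCC1(C)C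
A1 | alternative 1 | 2-ethenyl-1-(methoxymethoxy)-5-methyl-3-[(3-methylpenta-1,4-dien-3-yl)oxy]benzene | C=Cc1c(OCOC)cc(C)cc1OC(C)(C=C)C=C
A2 | alternative 1 | (2R)-2-ethenyl-5-(methoxymethoxy)-2,7-dimethyl-2H-chromene | Cc1cc(OCOC)c2c(c1)O[C@](C)(C=C)C=C2
A3 | alternative 2 | (R)-limonene | CC1=CC[C@@H](CC1)C(C)=C
A4 | alternative 2 | methyl 2-[(3R)-2-methyl-5-(2-methyl-1,3-dioxolan-2-yl)pent-1-en-3-yl]-3-oxopent-4-enoate | CC1(CC[C@@H](C(C)=C)C(C(=O)OC)C(=O)C=C)OCCO1
A5 | alternative 2 | methyl (2R)-3,3-dimethyl-2-[2-(2-methyl-1,3-dioxolan-2-yl)ethyl]-6-oxocyclohexane-1-carboxylate (both C1 epimers) | CC1(CC[C@@H]2C(C(=O)OC)C(=O)CCC2(C)C)OCCO1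
A6 | alternative 3 | methyl (1S,2R)-2-[(3R,4Z)-5-[2-bromo-6-(methoxymethoxy)-4-methylphenyl]-3-hydroxy-3-methylpent-4-en-1-yl]-3,3-dimethylcyclohexane-1-carboxylate | Cc1cc(OCOC)c(/C=C\[C@](C)(O)CC[C@@H]2[C@@H](C(=O)OC)CCCC2(C)C)c(Br)c1
A7 | alternative 3 | methyl (1S,2R)-2-{2-[(2R)-5-(methoxymethoxy)-2,7-dimethyl-2H-chromen-2-yl]ethyl}-3,3-dimethylcyclohexane-1-carboxylate | Cc1cc(OCOC)c2c(c1)O[C@](C)(CC[C@@H]1[C@@H](C(=O)OC)CCCC1(C)C)C=C2
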